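## Structural features

The atoms are numbered C1 (quaternary, geranyl), C2H2, C3H=C4(CH3), C5H, C6H2, C7H, C8(CH3)2, O9, C10=C11(prenyl), C12=O, C13(OH), C14(OH). Ring A is the cyclohexene C1-C2-C3-C4-C5-C14, ring B the cyclopentane C5-C6-C7-C13-C14, ring C the oxolane C7-C8-O9-C10-C13 and ring D the cyclohexenone C1-C12-C11-C10-C13-C14. C14 is shared by rings A, B and D and C13 by rings B, C and D, and O9-C10=C11-C12=O is a vinylogous ester that spans rings C and D. The five stereocentres are contiguous (C7-C13-C14-C1 with C5 on C14), three of them fully substituted; in the numbering used here the target is 1R,5S,7S,13R,14R. On ring B the hydrogens at C5 and C7 and both tertiary hydroxyls lie on one face and rings A, C and D on the other, so every ring fusion is cis and C8 sits on the concave side. The fragile groups are the vinylogous ester, the cis ditertiary diol (C14-OH is in a retro-aldol relation to C12=O) and four acid-sensitive trisubstituted olefins. The real difficulty is the C1-C14-C13 array of fully substituted carbons, the absolute configuration of a quaternary centre that carries two similar unsaturated chains, and the placement of C8 on the hindered face at C7. The key step uses the fact that C5 lies between C4 and the C14 carbinol: with C4 as a ketone, C4(=O)-C5-C14(OH) is an aldol relation inside ring A, and C6-C7-C8 is an acetate unit attached to the terminal carbon of a vinyl ketone.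

## Logic of the disconnections

Ring C of 24 is opened at O9-C10. This leads to 22 (as its bis-silyl ether), in which a tertiary alcohol at C8 faces a free vinylogous acid at C10; the forward step is a cyclodehydration, and it must be mild enough to spare the olefins.

The two C8-CH3 bonds of 22 are cut to give 21, where C8 is the carbonyl of an enol lactone onto O9. The lactone fixes C7 by a cis ring fusion. Its first reaction with a methyl nucleophile releases ring D as an unreactive vinylogous carboxylate, so C12 is protected without a separate step. The demand is a non-basic methyl nucleophile, so that the intermediate methyl ketone is not enolised.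

The acyl C8-O9 bond of 21 is cut to give 19, a phenyl thioester at C7 with a methyl ether at C10. Only the C7 epimer with C8 cis to C10 can lactonise, so the forward step can funnel both epimers into 21 as long as C7 can invert under the conditions. This is the element that makes C7 secure, since an aldol alone cannot be relied on to put C8 on the concave face.

The C4-CH3 bond of 19 is cut to the enol triflate 18, and that to the ketone 17. The ketone is removed only after ring B exists, because C5 can be corrected only while C4 is a carbonyl. The demand is kinetic enolisation toward C3 in the presence of a hindered thioester.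

The silyl ethers of 17 are removed to give 16, and the C7-C13 bond of 16 is cut to give 15. Ring B arises from a thioester enolate and the C13 ketone, the most electrophilic carbonyl left in 15. The closure requires C6 cis to C13, so the C5 epimer is selected at this point through the C4 ketone.

The key cut of 15 removes C5-C14 and C6-C7 and leads to 12 and 13. This gains the loss of ring A and two stereocentres. The demand is an acetate d2 reagent soft enough to ignore the 1,2-dione, and an aldol that chooses C14 over C12, which would also give a six-membered ring.

The C1-C2 bond of 12 is cut to give 9 and the dienone 11, which is made from 10. The quaternary centre is set by a conjugate addition of a vinylogous acid, and the demand is enantiofacial control at a planar anion.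

The C11-prenyl bond of 9 is cut to the acetate 5 (from 4) and the allylstannane 6. The prenyl group enters at the only unsubstituted quinone carbon, so no regiochemical choice is left.

The C1-geranyl bond of 4 is cut to 2 and 3; only one carbon of 2 is nucleophilic. The hydroxyl of 2 comes from 1 by hydrolysis at the symmetric stage. Hydrolysing a quinone that already carried an alkyl group would be unsafe, because the methoxy group next to the alkyl group is twisted out of conjugation and is expected to be the more labile one, which would put the hydroxyl on the wrong side.

## Other disconnections considered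

Alternative 1: The cut is C5-C14 in ring A, made by a sigmatropic shift rather than an aldol. The forward key step enolises and silylates the six-membered lactone A2 (ring O-C3-C2-C1-C14-C13) and lets the silyl ketene acetal rearrange through a boat, the only geometry open when C14 and C3 are bridged by C1-C2. This gives the ring A acid A1 with C1, C5 and C14 set.
- In its favour: the C3=C4 methyl olefin is formed directly, so no enol triflate and no coupling are needed. C5 and C14 come from a stereospecific transfer from the carbinol centre and the E olefin of A2, not from an equilibration. On these two points it is better than the chosen plan. The prenyl olefin at C7=C8 is kept for a later cationic closure of rings B and C that would set C7 without an epimerisable intermediate.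
- Against it here: A2 needs its own enantioselective synthesis with a quaternary C1 and a defined carbinol. After the rearrangement ring D must still be built on two adjacent fully substituted carbons, and C13 at the acid oxidation level needs two new C-C bonds.
- Comparison: structurally it solves ring A more cleanly, and mechanistically it is the more predictable step. In step economy it is clearly longer, because the chosen plan brings ring D in ready-made from a quinone.

Alternative 2: The cuts are C7-C13 and O9-C10. The forward key step treats the bicyclic epoxide A4 with a lithium amide base; the gamma-dienolate of the vinylogous ester opens the epoxide at C7 with inversion and the liberated C8 alkoxide displaces methoxide at C10, which gives the 13-deoxy tetracycle A3.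
- In its favour: two rings form in one operation. C7 is fixed stereospecifically by the epoxide, and the gem-dimethyl carbinol comes from a prenyl unit without an organometallic addition or an acid step. On C7 control and on the construction of ring C it is better than the chosen plan.
- Against it here: A3 lacks the C13 hydroxyl, so a late oxidation of a ring-fusion C-H is needed. A4 needs one epoxide of defined configuration among several trisubstituted olefins, which has to be carried from an early stage. The C14 alkoxide next to the dienolate invites retro-aldol opening.
- Comparison: in mechanism the cascade is at least as convincing as the aldol and lactone sequence used here. In structure it pays with the missing oxygen. In step economy it is roughly equal once the synthesis of A4 and the hydroxylation are counted.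

Alternative 3: The cuts are C5-C6 and C7-C13. The forward key step adds the C5 enolate of the enone ketol A6 to the acrylate A7 and lets the ester enolate close onto C13, which gives the tricyclic diol ester A5.
- In its favour: ring B and three stereocentres arise in one convergent step. A6 needs no thioester arm and should be available from a simple vinyl ketone adduct. C5 stays epimerisable through the C4 ketone, exactly as in the chosen plan, so on that point it is equal.
- Against it here: the C5-C6 bond is made intermolecularly at a carbon next to the quaternary C14, beside a C14 alkoxide that can trigger retro-aldol. The C7 question is the same as in the chosen plan, and a chelated ring closure is likely to place the ester on the wrong face. The ring A enone must be introduced beforehand and later transposed into the C3=C4 methyl olefin.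
- Comparison: structurally A5 is close to 16 of the chosen plan. Mechanistically the chosen plan makes the hindered C5-C14 bond intramolecularly and the easy C6-C7 bond at an unhindered vinyl ketone, which is the safer order. Step economy is similar, with extra redox steps on ring A in the alternative.

Key step: step 6

Remark on the chemistry: the cupreidine-derived catalyst of step 5 is assumed to give the R centre at C1; if the sense proves opposite, the cupreine-derived pseudo-enantiomer is used with no other change.

Remark on the chemistry: 16 to 19 are written with the C7 configuration of the target; any C7 epimer formed in step 7 is carried along and converges in step 11.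

## Route

Step 1
Reactants: 1 2,6-dimethoxy-1,4-benzoquinone
Product: 2 2-hydroxy-6-methoxy-1,4-benzoquinone
Conditions: NaOH (1.05 equiv), H2O/THF, 0 °C; then aq. HCl
Reagents that add atoms: sodium hydroxide, [Na+].[OH-]
Why: Hydroxide replaces one methoxy group by conjugate addition and elimination (hydrolysis of a vinylogous ester); the anion of 2 is deactivated, so the second methoxy group should survive, and the symmetry of 1 removes any regiochemical question.

Step 2
Reactants: 2 2-hydroxy-6-methoxy-1,4-benzoquinone; 3 geranyl bromide
Product: 4 3-geranyl-2-hydroxy-6-methoxy-1,4-benzoquinone (geranyl = (2E)-3,7-dimethylocta-2,6-dienyl)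
Conditions: LiH, DMSO, rt; then 3, LiI (cat.), rt
Reagents that add atoms: none
Why: C-allylation of the lithium salt of a 2-hydroxyquinone at its only nucleophilic carbon, a known alkylation of vinylogous acids; the tight lithium ion pair and the soft allylic halide favour C over O, and the E olefin of 3 is not touched.

Step 3
Reactants: 4 3-geranyl-2-hydroxy-6-methoxy-1,4-benzoquinone
Product: 5 2-acetoxy-3-geranyl-6-methoxy-1,4-benzoquinone
Conditions: Ac2O, pyridine, DMAP (cat.), CH2Cl2, 0 °C
Reagents that add atoms: acetic anhydride, CC(=O)OC(C)=O
Why: O-acetylation masks the acidic hydroxyl, which would otherwise protonate the allylstannane of step 4.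

Step 4
Reactants: 5 2-acetoxy-3-geranyl-6-methoxy-1,4-benzoquinone; 6 tributyl(3-methylbut-2-enyl)stannane
Product: 9 3-geranyl-2-hydroxy-6-methoxy-5-prenyl-1,4-benzoquinone, via acetoxyhydroquinone 7 (not isolated), via benzenetriol 8 (not isolated)
Conditions: 6, BF3·OEt2, CH2Cl2, -78 to -20 °C; aq. NaHCO3; then K2CO3, MeOH, air, rt; aq. HCl
Reagents that add atoms: none
Why: Lewis-acid-promoted allylation of a quinone by an allylstannane delivers the linear prenyl group to the only unsubstituted ring carbon and gives the hydroquinone 7; methanolysis of the acetate gives 8, which air oxidises to the hydroxyquinone.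

Step 5
Reactants: 9 3-geranyl-2-hydroxy-6-methoxy-5-prenyl-1,4-benzoquinone; 10 1,5-dichloropentan-3-one
Product: 12 (6R)-6-geranyl-3-methoxy-6-(3-oxopent-4-enyl)-4-prenylcyclohex-3-ene-1,2,5-trione, via penta-1,4-dien-3-one 11 (not isolated)
Conditions: 10 (3 equiv), Et3N, Et2O, 0 °C, filter; then 9, 9-O-(9-phenanthryl)cupreidine (10 mol %), CH2Cl2, -20 °C
Reagents that add atoms: none
Why: Double dehydrochlorination gives the dienone 11, and the bifunctional cinchona base adds the vinylogous acid 9 through its geranyl-bearing carbon to one enone (enantioselective Michael addition of an alpha-substituted cyclic 1,3-dicarbonyl compound to a vinyl ketone); O-addition is reversible, the excess of 11 suppresses double addition, and the catalyst, bound to the 1,2-dione side of the anion, sets the quaternary centre C1.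

Step 6
Reactants: 12 (6R)-6-geranyl-3-methoxy-6-(3-oxopent-4-enyl)-4-prenylcyclohex-3-ene-1,2,5-trione; 13 3-oxo-3-(phenylsulfanyl)propanoic acid
Product: 15 bicyclic ketol of rings A and D (C4 ketone; C14-OH cis to geranyl; CH2CH2C(=O)SPh on C5 cis to C13), via keto thioester 14 (not isolated)
Conditions: 13 (2 equiv), (R)-proline (30 mol %), THF/DMSO (4:1), 0 °C to rt
Reagents that add atoms: none
Why: Proposed new method: (R)-proline condenses with the vinyl ketone to an iminium ion, the enol of 13 adds to C6 (bond C6-C7) and loses CO2, and the enamine left at C4=C5 (14 is its hydrolysed form) attacks the C14 carbonyl (bond C5-C14) before hydrolysis releases the catalyst. The closest known reactions are the amine-catalysed decarboxylative Michael addition of malonic acid half thioesters to enones and the Hajos-Parrish type enamine aldol of 2,2-disubstituted cyclic 1,3-diones, which have not been joined in one flask on a trione of this kind. Ring A closes in a 6-(enolendo)-exo-trig aldol. C14 is controlled by C1, because the tether can reach only the carbonyl face syn to C2, which places the new hydroxyl cis to the geranyl group in a cis-fused bicycle. C5 is set under equilibrating enamine conditions and stays epimerisable through the C4 ketone, so either epimer can still serve in step 7. The step needs conjugate addition at the vinyl ketone and not at ring D, which the unhindered terminal enone and the tetrasubstituted C10=C11 bond secure. It also needs aldol at C14 and not at C12, although that closure would be six-membered as well; C14 is a non-conjugated ketone activated by the adjacent C13 carbonyl whereas C12 is a vinylogous ester carbonyl, and by analogy with the Wieland-Miescher series (R)-proline is the enantiomer that directs the enamine to the carbonyl in the position of C14. Proline at room temperature should stop at the ketol, so the C14 hydroxyl is kept.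

Step 7
Reactants: 15 bicyclic ketol of rings A and D
Product: 16 tricyclic diol thioester (rings A, B, D; C4 ketone; C13-OH and C14-OH cis; C(=O)SPh on C7)
Conditions: MgBr2·OEt2, iPr2NEt, CH2Cl2, 0 °C; pH 7 buffer
Reagents that add atoms: none
Why: Soft enolisation of the thioester and intramolecular aldol onto the magnesium-chelated C13 ketone closes ring B; the tether forces attack on the C13 face syn to C5, so the C13 hydroxyl ends up cis to that at C14, and only the C5 epimer with C6 cis to C13 can close while the other equilibrates through the C4 enolate; C7 is not relied on here.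

Step 8
Reactants: 16 tricyclic diol thioester
Product: 17 bis(trimethylsilyl) ether of 16
Conditions: Me3SiOSO2CF3, 2,6-lutidine, CH2Cl2, -78 to 0 °C
Reagents that add atoms: trimethylsilyl trifluoromethanesulfonate, C[Si](C)(C)OS(=O)(=O)C(F)(F)F
Why: Silylation of both hindered tertiary alcohols removes the acidic protons and blocks retro-aldol and acyl transfer to the C14 oxygen in the following steps; with lutidine the ketone should not be enol-silylated.

Step 9
Reactants: 17 bis(trimethylsilyl) ether of 16
Product: 18 enol triflate (C3=C4-OSO2CF3)
Conditions: KN(SiMe3)2, THF, -78 °C; then PhNTf2, -78 to -20 °C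
Reagents that add atoms: N-phenylbis(trifluoromethanesulfonimide), O=S(=O)(N(c1ccccc1)S(=O)(=O)C(F)(F)F)C(F)(F)F
Why: Kinetic deprotonation by the bulky amide takes the C3 methylene and not the ring-fusion C5-H or the hindered C7-H beside the silylated C13, and O-triflation fixes the enolate as the C3=C4 enol triflate.

Step 10
Reactants: 18 enol triflate
Product: 19 C4-methyl olefin (C3=C4(CH3); thioester on C7; C10-OMe)
Conditions: Pd(PPh3)4 (5 mol %), SnMe4, LiCl, DMF, 60 °C
Reagents that add atoms: tetramethylstannane, C[Sn](C)(C)C
Why: Stille coupling of the enol triflate with a methyl stannane under neutral conditions; zerovalent palladium with a stannane should leave the thioester, which would not survive methylzinc or methylmagnesium reagents.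

Step 11
Reactants: 19 C4-methyl olefin
Product: 21 enol lactone (C8(=O)-O9-C10; rings B and C cis-fused), via C10 hydroxy thioester 20 (not isolated)
Conditions: LiI, EtOAc, 75 °C; concentrate; then AgOCOCF3, iPr2NEt, MeCN, rt to 40 °C
Reagents that add atoms: none
Why: Iodide demethylates the vinylogous methyl ester at the methyl carbon, and the silver salt activates the thioester for acyl transfer to the vinylogous carboxylate oxygen; only the epimer with C8 cis to C10 can lactonise, and the other is expected to converge through the silver-activated enolate or the acyl ketene at C7, which is reprotonated to the cis-fused lactone.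

Step 12
Reactants: 21 enol lactone
Product: 22 tertiary alcohol (C8(CH3)2OH) with free vinylogous acid at C10
Conditions: MeLi, CeCl3, THF, -78 °C; aq. NH4Cl
Reagents that add atoms: methyllithium, [Li]C
Why: The first organocerium addition opens the activated enol ester to a methyl ketone and leaves ring D as an unreactive vinylogous carboxylate, and the second adds to the ketone; the reagent is weakly basic, so C7 should not be enolised.

Step 13
Reactants: 22 tertiary alcohol with free vinylogous acid
Product: 24 CNP0323114.1, via silylated tetracycle 23 (not isolated)
Conditions: 10-camphorsulfonic acid (20 mol %), CH2Cl2, 4 Å MS, rt; then MeOH, rt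
Reagents that add atoms: none
Why: Acid-catalysed intramolecular vinylogous esterification joins the C8 hydroxyl to C10 in a five-membered ring (by addition and loss of water, or by capture of the C8 cation by O9), and methanolysis then removes both silyl ethers; no stereocentre is touched.

## Compound list

1 | 2,6-dimethoxy-1,4-benzoquinone | COC1=CC(=O)C=C(OC)C1=O | starting material
2 | 2-hydroxy-6-methoxy-1,4-benzoquinone | COC1=CC(=O)C=C(O)C1=O | intermediate
3 | geranyl bromide | CC(C)=CCC/C(C)=C/CBr | starting material
4 | 3-geranyl-2-hydroxy-6-methoxy-1,4-benzoquinone | CC(C)=CCC/C(C)=C/CC1=C(O)C(=O)C(OC)=CC1=O | intermediate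
5 | 2-acetoxy-3-geranyl-6-methoxy-1,4-benzoquinone | CC(C)=CCC/C(C)=C/CC1=C(OC(C)=O)C(=O)C(OC)=CC1=O | intermediate
6 | tributyl(3-methylbut-2-enyl)stannane | CC(C)=CC[Sn](CCCC)(CCCC)CCCC | starting material
7 | 2-acetoxy-3-geranyl-6-methoxy-5-prenylbenzene-1,4-diol | CC(C)=CCC/C(C)=C/Cc1c(OC(C)=O)c(O)c(OC)c(CC=C(C)C)c1O | intermediate
8 | 3-geranyl-6-methoxy-5-prenylbenzene-1,2,4-triol | CC(C)=CCC/C(C)=C/Cc1c(O)c(O)c(OC)c(CC=C(C)C)c1O | intermediate
9 | 3-geranyl-2-hydroxy-6-methoxy-5-prenyl-1,4-benzoquinone | CC(C)=CCC/C(C)=C/CC1=C(O)C(=O)C(OC)=C(CC=C(C)C)C1=O | intermediate
10 | 1,5-dichloropentan-3-one | ClCCC(=O)CCCl | starting material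
11 | penta-1,4-dien-3-one | C=CC(=O)C=C | intermediate
12 | (6R)-6-geranyl-3-methoxy-6-(3-oxopent-4-enyl)-4-prenylcyclohex-3-ene-1,2,5-trione | CC(C)=CCC/C(C)=C/C[C@@]1(CCC(=O)C=C)C(=O)C(=O)C(OC)=C(CC=C(C)C)C1=O | intermediate
13 | 3-oxo-3-(phenylsulfanyl)propanoic acid | OC(=O)CC(=O)Sc1ccccc1 | starting material
14 | (6R)-6-[3,7-dioxo-7-(phenylsulfanyl)heptyl]-6-geranyl-3-methoxy-4-prenylcyclohex-3-ene-1,2,5-trione | CC(C)=CCC/C(C)=C/C[C@@]1(CCC(=O)CCCC(=O)Sc2ccccc2)C(=O)C(=O)C(OC)=C(CC=C(C)C)C1=O | intermediate
15 | bicyclic ketol, rings A and D (C4 ketone; C14-OH cis to geranyl; thioester arm on C5 cis to C13) | CC(C)=CCC/C(C)=C/C[C@]12CCC(=O)[C@H](CCC(=O)Sc3ccccc3)[C@]2(O)C(=O)C(OC)=C(CC=C(C)C)C1=O | intermediate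
16 | tricyclic diol thioester, rings A, B, D (cis diol at C13 and C14; C(=O)SPh on C7 cis to C10) | CC(C)=CCC/C(C)=C/C[C@]12CCC(=O)[C@@H]3C[C@H](C(=O)Sc4ccccc4)[C@](O)(C(OC)=C(CC=C(C)C)C1=O)[C@@]32O | intermediate
17 | 13,14-bis(trimethylsilyl) ether of 16 | CC(C)=CCC/C(C)=C/C[C@]12CCC(=O)[C@@H]3C[C@H](C(=O)Sc4ccccc4)[C@](O[Si](C)(C)C)(C(OC)=C(CC=C(C)C)C1=O)[C@@]32O[Si](C)(C)C | intermediate
18 | C3=C4 enol triflate of 17 | CC(C)=CCC/C(C)=C/C[C@]12CC=C(OS(=O)(=O)C(F)(F)F)[C@@H]3C[C@H](C(=O)Sc4ccccc4)[C@](O[Si](C)(C)C)(C(OC)=C(CC=C(C)C)C1=O)[C@@]32O[Si](C)(C)C | intermediate
19 | C4-methyl olefin (thioester on C7, methyl ether at C10, bis-silyl ether) | CC(C)=CCC/C(C)=C/C[C@]12CC=C(C)[C@@H]3C[C@H](C(=O)Sc4ccccc4)[C@](O[Si](C)(C)C)(C(OC)=C(CC=C(C)C)C1=O)[C@@]32O[Si](C)(C)C | intermediate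
20 | C10 hydroxy thioester (vinylogous acid, present as its lithium salt) | CC(C)=CCC/C(C)=C/C[C@]12CC=C(C)[C@@H]3C[C@H](C(=O)Sc4ccccc4)[C@](O[Si](C)(C)C)(C(O)=C(CC=C(C)C)C1=O)[C@@]32O[Si](C)(C)C | intermediate
21 | enol lactone, rings A to D with C8 as lactone carbonyl (bis-silyl ether) | CC(C)=CCC/C(C)=C/C[C@]12CC=C(C)[C@@H]3C[C@@H]4C(=O)OC(=C(CC=C(C)C)C1=O)[C@]4(O[Si](C)(C)C)[C@@]32O[Si](C)(C)C | intermediate
22 | C8 dimethyl carbinol with free vinylogous acid at C10 (bis-silyl ether) | CC(C)=CCC/C(C)=C/C[C@]12CC=C(C)[C@@H]3C[C@H](C(C)(C)O)[C@](O[Si](C)(C)C)(C(O)=C(CC=C(C)C)C1=O)[C@@]32O[Si](C)(C)C | intermediate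
23 | 13,14-bis(trimethylsilyl) ether of the target | CC(C)=CCC/C(C)=C/C[C@]12CC=C(C)[C@@H]3C[C@@H]4C(C)(C)OC(=C(CC=C(C)C)C1=O)[C@]4(O[Si](C)(C)C)[C@@]32O[Si](C)(C)C | intermediate
24 | CNP0323114.1 (1R,5S,7S,13R,14R in the numbering used here) | CC(C)=CCC/C(C)=C/C[C@]12CC=C(C)[C@@H]3C[C@@H]4C(C)(C)OC(=C(CC=C(C)C)C1=O)[C@]4(O)[C@@]32O | target

## Step count and least certain steps

Total step count: 13. Longest linear sequence: 13 steps (1 to 24).

Step 6 (key step). The likely failures are these:
- loss of the catalyst by addition and elimination at C10 or by condensation with the 1,2-dione;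
- decarboxylative aldol addition of 13 to C14 in place of conjugate addition;
- retro-Michael fragmentation of 12 through its C3 enamine;
- dehydration of the ketol;
- protonative decarboxylation of 13 before it has added.

All of these follow from running two amine-mediated events on a substrate with several strong electrophiles. The fallback uses known chemistry in two flasks. It sets out from 12 and 13: a tertiary amine (Et3N, catalytic, THF) promotes only the decarboxylative Michael addition and 14 is isolated. A separate Hajos-Parrish type aldol with (R)-proline in DMSO then gives 15, where the route is rejoined. It makes no new compound (F0).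

Step 5. The risk is poor enantiofacial discrimination at the planar anion of 9, whose two flanks differ only remotely, together with competing double addition to 11. The fallback gives up asymmetric catalysis. From 9 and 11 an achiral amine base gives the racemic trione F1, which is resolved by preparative chromatography on a chiral stationary phase. The route is rejoined at 12.

Step 7. The magnesium aldolate may transfer the acyl group to the C13 or C14 oxygen, the alpha-ketol at C14/C13 may undergo a 1,2-shift, or C14 may open by retro-aldol before C7 attacks. All three arise from a free C14 hydroxyl next to a Lewis acid. The fallback protects first and changes the mode of enolisation. From 15, silylation with Me3SiOSO2CF3 and 2,6-lutidine gives the C14 silyl ether F2. A catalytic amidine base (DBU, MeCN) then closes ring B through an open, metal-free aldol to the mono-silyl ether F3. A second silylation rejoins the route at 17.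

Step 11. Epimerisation at C7 may be too slow, the C7 enolate may instead eliminate the C13 silanolate, or liberated thiolate may add to C10. The fallback separates the events and makes the planar acyl intermediate on purpose. From 19, silver-promoted hydrolysis of the thioester (AgOCOCF3, aqueous THF) gives the carboxylic acid F4. LiI demethylation gives the seco acid F5. A Yamaguchi lactonisation (2,4,6-trichlorobenzoyl chloride, Et3N, DMAP), which passes through the mixed anhydride and its ketene, closes the lactone and rejoins the route at 21.

Step 13. The acid may add the ring D enol to the neighbouring prenyl olefin, or eliminate the tertiary alcohol, faster than ring C closes. The fallback closes ring C under base and avoids the free vinylogous acid. It sets out from 19, using the C7 epimer with C8 cis to C10 and separating the other if present. MeLi and CeCl3 convert the thioester into the carbinol F6, which keeps the C10 methyl ether. KN(SiMe3)2 in THF then lets the C8 alkoxide add to C10 and expel methoxide. This rejoins the route at 23, which is desilylated as in the second stage of step 13.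

## Further compounds

F0 | step 6 | none | none
F1 | step 5 | racemic 6-geranyl-3-methoxy-6-(3-oxopent-4-enyl)-4-prenylcyclohex-3-ene-1,2,5-trione | CC(C)=CCC/C(C)=C/CC1(CCC(=O)C=C)C(=O)C(=O)C(OC)=C(CC=C(C)C)C1=O
F2 | step 7 | C14 trimethylsilyl ether of 15 | CC(C)=CCC/C(C)=C/C[C@]12CCC(=O)[C@H](CCC(=O)Sc3ccccc3)[C@]2(O[Si](C)(C)C)C(=O)C(OC)=C(CC=C(C)C)C1=O
F3 | step 7 | C14 mono(trimethylsilyl) ether of 16 | CC(C)=CCC/C(C)=C/C[C@]12CCC(=O)[C@@H]3C[C@H](C(=O)Sc4ccccc4)[C@](O)(C(OC)=C(CC=C(C)C)C1=O)[C@@]32O[Si](C)(C)C
F4 | step 11 | C8 carboxylic acid of 19 (C10 methyl ether kept) | CC(C)=CCC/C(C)=C/C[C@]12CC=C(C)[C@@H]3C[C@H](C(O)=O)[C@](O[Si](C)(C)C)(C(OC)=C(CC=C(C)C)C1=O)[C@@]32O[Si](C)(C)C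
F5 | step 11 | seco acid (C8 carboxylic acid, C10 vinylogous acid) | CC(C)=CCC/C(C)=C/C[C@]12CC=C(C)[C@@H]3C[C@H](C(O)=O)[C@](O[Si](C)(C)C)(C(O)=C(CC=C(C)C)C1=O)[C@@]32O[Si](C)(C)C
F6 | step 13 | C8 dimethyl carbinol with C10 methyl ether | CC(C)=CCC/C(C)=C/C[C@]12CC=C(C)[C@@H]3C[C@H](C(C)(C)O)[C@](O[Si](C)(C)C)(C(OC)=C(CC=C(C)C)C1=O)[C@@]32O[Si](C)(C)C
A1 | alternative 1 | ring A acid with C1, C5 and C14 set | CC(C)=CCC/C(C)=C/C[C@@]1(C(=O)OC)CC=C(C)[C@H](CC=C(C)C)[C@]1(OCOC)C(O)=O
A2 | alternative 1 | six-membered lactone (ring O-C3-C2-C1-C14-C13; C1 with geranyl and CO2Me; C14 with OCH2OCH3, either epimer; C3 S with the (E)-6-methylhepta-2,5-dien-2-yl group) | CC(C)=CCC/C(C)=C/C[C@@]1(C(=O)OC)C[C@H](OC(=O)C1OCOC)/C(C)=C/CC=C(C)C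
A3 | alternative 2 | 13-deoxy tetracycle | CC(C)=CCC/C(C)=C/C[C@]12CC=C(C)[C@@H]3C[C@@H]4C(C)(C)OC(=C(CC=C(C)C)C1=O)[C@@H]4[C@@]32O
A4 | alternative 2 | bicyclic vinylogous methyl ester (rings A and D, C13H2, C14-OH) with the C7/C8 epoxide on the C5 side chain | CC(C)=CCC/C(C)=C/C[C@]12CC=C(C)[C@H](C[C@@H]3OC3(C)C)[C@]2(O)CC(OC)=C(CC=C(C)C)C1=O
A5 | alternative 3 | tricyclic diol ester with C4 ketone and C2=C3 | CC(C)=CCC/C(C)=C/C[C@]12C=CC(=O)[C@@H]3C[C@H](C(=O)OC)[C@](O)(C(OC)=C(CC=C(C)C)C1=O)[C@@]32O
A6 | alternative 3 | bicyclic enone ketol (rings A and D, C2=C3-C4=O, C5H2, C14-OH, C13 ketone) | CC(C)=CCC/C(C)=C/C[C@]12C=CC(=O)C[C@]2(O)C(=O)C(OC)=C(CC=C(C)C)C1=O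
A7 | alternative 3 | methyl acrylate | C=CC(=O)OC
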